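## Retrosynthetic overview

1. Target 16 ⇐ silyl ether 15 (deprotection) ⇐ 2-(2-arylallyl)phenol 14: ring C is closed last through the O1–C2 bond by a photoredox anti-Markovnikov hydroetherification in which a chiral thiol sets C3.
2. 14 ⇐ aryl 2-arylallyl ether 13 (aromatic Claisen, C4–C4a) ⇐ 2-prenylresorcinol 12 + 2-arylallyl alcohol 6 (Mitsunobu, C–O).
3. 6 ⇐ chromenyl methyl ketone 3 (methylenation/silylation, allylic oxidation) ⇐ 2,4-dihydroxyacetophenone 1 + prenal 2.
4. 12 ⇐ resorcinol 7 + prenyl bromide 9 (MOM-directed ortho-lithiation).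
5. Ring order: the pyran ring of the ring-B chromene first (step 1), the dihydropyran ring C last (step 8); benzene rings A and B are bought.

Assumption: the single stereocentre written [C@H] is C3 of the chroman and is (S); rings are lettered A (resorcinol-derived benzene), B (chromene benzene) and C (dihydropyran).

## Route

Step 1
Reactants: 1 2,4-dihydroxyacetophenone; 2 3-methylbut-2-enal (prenal)
Product: 3 1-(5-hydroxy-2,2-dimethyl-2H-chromen-6-yl)ethan-1-one
Conditions: pyridine, 140 °C, sealed tube, 16 h
Reagents that add atoms: none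
Why: Pyridine-mediated phenol–enal chromenylation (aldol-type C-alkylation at C3, dehydration to an ortho-quinone methide, oxa-6π electrocyclisation) is established for 2,4-dihydroxyaryl ketones and gives the angular 5-hydroxy-6-acyl chromene because the chelated 2-OH stays out of the reaction; no stereocentre is formed.

Step 2
Reactants: 3 1-(5-hydroxy-2,2-dimethyl-2H-chromen-6-yl)ethan-1-one
Product: 5 tert-butyl{[2,2-dimethyl-6-(prop-1-en-2-yl)-2H-chromen-5-yl]oxy}dimethylsilane, via potassium phenoxide 4 (not isolated)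
Conditions: Ph3PCH3Br (1.5 equiv), KOtBu (2.6 equiv), THF, 0 °C to rt; then TBSCl (2 equiv), DMF, rt
Reagents that add atoms: methyltriphenylphosphonium bromide, C[P+](c1ccccc1)(c1ccccc1)c1ccccc1.[Br-]; tert-butyldimethylsilyl chloride, CC(C)(C)[Si](C)(C)Cl
Why: Wittig methylenation of an ortho-hydroxyaryl methyl ketone runs on the phenoxide with excess ylide, and trapping that phenoxide in the same flask with TBSCl masks the phenol that would otherwise cyclise onto the allylic carbon in steps 3 and 6; no stereocentre is formed.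

Step 3
Reactants: 5 tert-butyl{[2,2-dimethyl-6-(prop-1-en-2-yl)-2H-chromen-5-yl]oxy}dimethylsilane
Product: 6 2-{5-[(tert-butyldimethylsilyl)oxy]-2,2-dimethyl-2H-chromen-6-yl}prop-2-en-1-ol
Conditions: SeO2 (0.3 equiv), t-BuOOH (2 equiv), CH2Cl2, 0 °C to rt
Reagents that add atoms: selenium dioxide (catalytic oxygen carrier), O=[Se]=O; tert-butyl hydroperoxide (terminal oxygen source), CC(C)(C)OO
Why: SeO2-catalysed allylic oxidation (ene reaction, then [2,3]-sigmatropic shift) can only attack the isopropenyl CH3, because the chromene alkene has no allylic hydrogen and the prenyl group is not yet in the molecule; no stereocentre is formed.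

Step 4
Reactants: 7 resorcinol
Product: 8 1,3-bis(methoxymethoxy)benzene
Conditions: NaH (2.4 equiv), MOMCl (2.4 equiv), DMF, 0 °C to rt
Reagents that add atoms: chloromethyl methyl ether, COCCl
Why: Williamson-type O-alkylation of the bis-phenoxide gives the bis-MOM ether, whose two acetal oxygens are the directing groups for step 5.

Step 5
Reactants: 8 1,3-bis(methoxymethoxy)benzene; 9 1-bromo-3-methylbut-2-ene (prenyl bromide)
Product: 12 2-(3-methylbut-2-en-1-yl)benzene-1,3-diol, via aryllithium 10 (not isolated), via bis-MOM prenylarene 11 (not isolated)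
Conditions: n-BuLi, THF, 0 °C; CuI (10 mol%), then 9, −78 °C to rt; then HCl (cat.), MeOH, 40 °C
Reagents that add atoms: none
Why: Directed ortho-metalation between the two MOM ethers gives the 2-lithio species regiospecifically, copper-catalysed SN2 allylation installs the prenyl group without allylic transposition, and mild acidic methanolysis (transacetalisation) frees both phenols.

Step 6
Reactants: 6 2-{5-[(tert-butyldimethylsilyl)oxy]-2,2-dimethyl-2H-chromen-6-yl}prop-2-en-1-ol; 12 2-(3-methylbut-2-en-1-yl)benzene-1,3-diol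
Product: 13 3-[(2-{5-[(tert-butyldimethylsilyl)oxy]-2,2-dimethyl-2H-chromen-6-yl}prop-2-en-1-yl)oxy]-2-(3-methylbut-2-en-1-yl)phenol
Conditions: PPh3, DIAD, THF, 0 °C to rt (12 in threefold excess, recovered)
Reagents that add atoms: none
Why: Mitsunobu etherification of a phenol with a primary allylic alcohol; 12 is symmetric so only mono- versus bis-alkylation matters (handled by the excess), and SN2 versus SN2′ attack is irrelevant because both allyl termini are CH2.

Step 7
Reactants: 13 3-[(2-{5-[(tert-butyldimethylsilyl)oxy]-2,2-dimethyl-2H-chromen-6-yl}prop-2-en-1-yl)oxy]-2-(3-methylbut-2-en-1-yl)phenol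
Product: 14 4-(2-{5-[(tert-butyldimethylsilyl)oxy]-2,2-dimethyl-2H-chromen-6-yl}prop-2-en-1-yl)-2-(3-methylbut-2-en-1-yl)benzene-1,3-diol
Conditions: PhNEt2, 185 °C, sealed tube, Ar, 3 h
Reagents that add atoms: none
Why: Aromatic Claisen rearrangement ([3,3]-sigmatropic shift, then rearomatising tautomerisation) moves the 2-arylallyl group to the only free ortho carbon, the prenyl group blocking the other; the para route through the blocked position would give the same constitution because the resorcinol becomes symmetric again, and the amine solvent keeps the acid-sensitive 2-arylpropene from closing to a dihydrobenzofuran.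

Step 8
Reactants: 14 4-(2-{5-[(tert-butyldimethylsilyl)oxy]-2,2-dimethyl-2H-chromen-6-yl}prop-2-en-1-yl)-2-(3-methylbut-2-en-1-yl)benzene-1,3-diol
Product: 15 (3S)-3-{5-[(tert-butyldimethylsilyl)oxy]-2,2-dimethyl-2H-chromen-6-yl}-8-(3-methylbut-2-en-1-yl)-3,4-dihydro-2H-chromen-7-ol
Conditions: Mes-Acr-Ph+ BF4− (5 mol%), chiral peptide thiol (10 mol%, of the enantiomeric series that gives the (3S) product), 2,6-lutidine (10 mol%), ClCH2CH2Cl (0.02 M), 450 nm LEDs, −20 °C, Ar
Reagents that add atoms: none
Why: Proposed new method: an enantioselective anti-Markovnikov (6-endo) photoredox hydroetherification in which excited 3,6-di-tert-butyl-9-mesityl-10-phenylacridinium tetrafluoroborate oxidises the electron-rich 2-arylpropene of 14 (a para-alkoxy styrene, about +1.2 to +1.4 V vs SCE, far below the prenyl alkene near +2 V) to its radical cation, the ortho phenol oxygen adds to the unsubstituted CH2 terminus to forge the O1–C2 bond and ring C, and the resulting planar tertiary benzylic C3 radical is quenched by hydrogen-atom transfer from the cysteine thiol of the β-turn peptide N-Boc-Cys-Pro-Aib-Phe-NMe2 (Pro opposite in hand to Cys and Phe), which is anchored by hydrogen bonds to the ring-A 7-OH and the new ring oxygen and must deliver H to the Re face (O–CH2, aryl, benzylic CH2 clockwise) to give (3S); the thiyl radical is returned to the thiol by the acridine radical and the released proton, and 2,6-lutidine suppresses acid-catalysed Markovnikov closure; the closest known chemistry is the racemic acridinium/thiol anti-Markovnikov hydroetherification of alkenols together with peptide-thiol enantioselective hydrogen-atom transfer in photoredox deracemisation, whose combination to set a stereocentre beta to a new C–O bond has not been shown, so the sense of induction cannot be predicted and both mirror-image peptides must be tested.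

Step 9
Reactants: 15 (3S)-3-{5-[(tert-butyldimethylsilyl)oxy]-2,2-dimethyl-2H-chromen-6-yl}-8-(3-methylbut-2-en-1-yl)-3,4-dihydro-2H-chromen-7-ol
Product: 16 (3S)-3-(5-hydroxy-2,2-dimethyl-2H-chromen-6-yl)-8-(3-methylbut-2-en-1-yl)-3,4-dihydro-2H-chromen-7-ol
Conditions: KHF2 (2 equiv), MeOH, rt
Reagents that add atoms: none
Why: Fluoride-mediated cleavage of the phenolic silyl ether under near-neutral conditions leaves the prenyl group, the chromene and the non-acidic C3 stereocentre untouched.

## Compound list

1 | 2,4-dihydroxyacetophenone | CC(=O)c1ccc(O)cc1O | starting material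
2 | 3-methylbut-2-enal (prenal) | CC(C)=CC=O | starting material
3 | 1-(5-hydroxy-2,2-dimethyl-2H-chromen-6-yl)ethan-1-one | CC(=O)c1ccc2c(c1O)C=CC(C)(C)O2 | intermediate
4 | potassium 2,2-dimethyl-6-(prop-1-en-2-yl)-2H-chromen-5-olate | C=C(C)c1ccc2c(c1[O-])C=CC(C)(C)O2.[K+] | intermediate (not isolated)
5 | tert-butyl{[2,2-dimethyl-6-(prop-1-en-2-yl)-2H-chromen-5-yl]oxy}dimethylsilane | C=C(C)c1ccc2c(c1O[Si](C)(C)C(C)(C)C)C=CC(C)(C)O2 | intermediate
6 | 2-{5-[(tert-butyldimethylsilyl)oxy]-2,2-dimethyl-2H-chromen-6-yl}prop-2-en-1-ol | C=C(CO)c1ccc2c(c1O[Si](C)(C)C(C)(C)C)C=CC(C)(C)O2 | intermediate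
7 | resorcinol (benzene-1,3-diol) | Oc1cccc(O)c1 | starting material
8 | 1,3-bis(methoxymethoxy)benzene | COCOc1cccc(OCOC)c1 | intermediate
9 | 1-bromo-3-methylbut-2-ene (prenyl bromide) | CC(C)=CCBr | starting material
10 | [2,6-bis(methoxymethoxy)phenyl]lithium | [Li]c1c(OCOC)cccc1OCOC | intermediate (not isolated)
11 | 1,3-bis(methoxymethoxy)-2-(3-methylbut-2-en-1-yl)benzene | CC(C)=CCc1c(OCOC)cccc1OCOC | intermediate (not isolated)
12 | 2-(3-methylbut-2-en-1-yl)benzene-1,3-diol (2-prenylresorcinol) | CC(C)=CCc1c(O)cccc1O | intermediate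
13 | 3-[(2-{5-[(tert-butyldimethylsilyl)oxy]-2,2-dimethyl-2H-chromen-6-yl}prop-2-en-1-yl)oxy]-2-(3-methylbut-2-en-1-yl)phenol | CC(C)=CCc1c(O)cccc1OCC(=C)c1ccc2c(c1O[Si](C)(C)C(C)(C)C)C=CC(C)(C)O2 | intermediate
14 | 4-(2-{5-[(tert-butyldimethylsilyl)oxy]-2,2-dimethyl-2H-chromen-6-yl}prop-2-en-1-yl)-2-(3-methylbut-2-en-1-yl)benzene-1,3-diol | CC(C)=CCc1c(O)ccc(CC(=C)c2ccc3c(c2O[Si](C)(C)C(C)(C)C)C=CC(C)(C)O3)c1O | intermediate
15 | (3S)-3-{5-[(tert-butyldimethylsilyl)oxy]-2,2-dimethyl-2H-chromen-6-yl}-8-(3-methylbut-2-en-1-yl)-3,4-dihydro-2H-chromen-7-ol | CC(C)=CCc1c(O)ccc2c1OC[C@H](c1ccc3c(c1O[Si](C)(C)C(C)(C)C)C=CC(C)(C)O3)C2 | intermediate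
16 | (3S)-3-(5-hydroxy-2,2-dimethyl-2H-chromen-6-yl)-8-(3-methylbut-2-en-1-yl)-3,4-dihydro-2H-chromen-7-ol | CC(C)=CCc1c(O)ccc2c1OC[C@H](c1ccc3c(c1O)C=CC(C)(C)O3)C2 | target

## Step count and risks

Total step count: 9.
Longest linear sequence: 7 steps (steps 1, 2, 3, 6, 7, 8, 9; 1 → 3 → 5 → 6 → 13 → 14 → 15 → 16).

Steps most likely to fail:

**Step 8 (proposed new method).** The risks are low enantioselectivity in the hydrogen-atom transfer, competitive reversible oxidation of the resorcinol ring, side reactions of the chromene radical cation on long irradiation, thiyl-mediated migration of the 1,1-disubstituted alkene into conjugation, and background Markovnikov closure. The fallback uses known chemistry, sets out from 14 and comes back at 15. Cobalt-catalysed enantioselective hydroboration of the 1,1-disubstituted aryl alkene is run with a CoCl2 complex of a chiral iminopyridine–oxazoline ligand, NaBHEt3 as activator and HBpin in THF at rt. HBpin is used in excess because the two phenols are O-borylated first and freed again on work-up, and this catalyst class leaves internal and trisubstituted alkenes alone. With the ligand hand that gives the (S) series, this affords 4-[(2S)-2-{5-[(tert-butyldimethylsilyl)oxy]-2,2-dimethyl-2H-chromen-6-yl}-3-(4,4,5,5-tetramethyl-1,3,2-dioxaborolan-2-yl)propyl]-2-(3-methylbut-2-en-1-yl)benzene-1,3-diol F1. Oxidation with NaBO3·4H2O in THF/water gives 4-[(2S)-2-{5-[(tert-butyldimethylsilyl)oxy]-2,2-dimethyl-2H-chromen-6-yl}-3-hydroxypropyl]-2-(3-methylbut-2-en-1-yl)benzene-1,3-diol F2. An intramolecular Mitsunobu etherification (PPh3, DIAD, THF, 0 °C) then closes ring C through the only phenol that can form a six-membered ring, the ring-B oxygen being silylated, and delivers 15. In this variant the stereocentre is set in the hydrometalation and the C–O bond only closes the ring.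

**Step 3.** SeO2/t-BuOOH may over-oxidise to the 2-arylacrolein or attack the electron-rich chromene. The fallback sets out from 3 and comes back at 6, bypassing 5. Silylation of 3 (TBSCl, imidazole, DMF) gives 1-{5-[(tert-butyldimethylsilyl)oxy]-2,2-dimethyl-2H-chromen-6-yl}ethan-1-one F3. Kinetic enol triflation (KN(SiMe3)2, PhNTf2, THF, −78 °C) gives 1-{5-[(tert-butyldimethylsilyl)oxy]-2,2-dimethyl-2H-chromen-6-yl}ethenyl trifluoromethanesulfonate F4. Stille hydroxymethylation with Bu3SnCH2OH (Pd(PPh3)4, LiCl, dioxane, 90 °C) then gives 6. This replaces the C–H oxidation by a C–C coupling.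

**Step 7.** At 185 °C the product 14 can close thermally to the 2-aryl-2-methyl-2,3-dihydrobenzofuran, or the prenyl group can take part in Cope-type scrambling. The fallback sets out from 6 (with 12) and comes back at 14, bypassing 13. Appel bromination of 6 (CBr4, PPh3, CH2Cl2, 0 °C) gives tert-butyl{[6-(3-bromoprop-1-en-2-yl)-2,2-dimethyl-2H-chromen-5-yl]oxy}dimethylsilane F5. The monosodium salt of 12 (NaH, toluene, rt) is then C-allylated with F5 at the ortho carbon, as alkali phenoxides are in non-polar solvents. The only aromatisable positions of 12 are the two equivalent ones, so this gives 14 directly without heating.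

## Further compounds

F1 | step 8 | 4-[(2S)-2-{5-[(tert-butyldimethylsilyl)oxy]-2,2-dimethyl-2H-chromen-6-yl}-3-(4,4,5,5-tetramethyl-1,3,2-dioxaborolan-2-yl)propyl]-2-(3-methylbut-2-en-1-yl)benzene-1,3-diol | CC(C)=CCc1c(O)ccc(C[C@H](CB2OC(C)(C)C(C)(C)O2)c2ccc3c(c2O[Si](C)(C)C(C)(C)C)C=CC(C)(C)O3)c1O
F2 | step 8 | 4-[(2S)-2-{5-[(tert-butyldimethylsilyl)oxy]-2,2-dimethyl-2H-chromen-6-yl}-3-hydroxypropyl]-2-(3-methylbut-2-en-1-yl)benzene-1,3-diol | CC(C)=CCc1c(O)ccc(C[C@H](CO)c2ccc3c(c2O[Si](C)(C)C(C)(C)C)C=CC(C)(C)O3)c1O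
F3 | step 3 | 1-{5-[(tert-butyldimethylsilyl)oxy]-2,2-dimethyl-2H-chromen-6-yl}ethan-1-one | CC(=O)c1ccc2c(c1O[Si](C)(C)C(C)(C)C)C=CC(C)(C)O2
F4 | step 3 | 1-{5-[(tert-butyldimethylsilyl)oxy]-2,2-dimethyl-2H-chromen-6-yl}ethenyl trifluoromethanesulfonate | C=C(OS(=O)(=O)C(F)(F)F)c1ccc2c(c1O[Si](C)(C)C(C)(C)C)C=CC(C)(C)O2
F5 | step 7 | tert-butyl{[6-(3-bromoprop-1-en-2-yl)-2,2-dimethyl-2H-chromen-5-yl]oxy}dimethylsilane | C=C(CBr)c1ccc2c(c1O[Si](C)(C)C(C)(C)C)C=CC(C)(C)O2
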